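The amber, grey and red runs, with [starting material] from 0.021 M to 0.043 M, read 23%, 24% and 23% of intermediate at 5.00 min. Within the scatter of 2 percentage points, the percent reading at that time does not move with the charge, as in pseudo-first-order behaviour, and your hunch that dosing pays can lean on that. Here is the quick number you asked for.

| flask | starting material | partner | remark | time |
|---|---|---|---|---|
| amber | 0.043 M | 0.086 M | run made earlier |  |
| grey | 0.021 M | 0.086 M | run made earlier |  |
| red | 0.032 M | 0.086 M | run made earlier |  |
| delta | 0.043 M | 0.0860 M (fed, over 4.80 min) | all but partner at the start; partner goes in evenly over 4.80 min, the run ends at 6.0 min | 6.0 min |
| zeta | 0.043 M (fed, over 4.80 min) | 0.0860 M | a stirred flask in which starting material is dosed at a steady rate over 4.80 min without added volume, worked up at 6.0 min | 6.0 min |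
| alpha | 0.043 M | 0.0860 M | a closed flask charged with all of it at once and left for 6.0 min | 6.0 min |
| gamma | 0.043 M | 0.0860 M | a single well-mixed tank run continuously and read at steady state, 6.0 min in it on average |  |

- amber (time / min: intermediate / %, product / %): 1.50: 36, 2; 3.00: 40, 5; 5.00: 23, 7; 6.00: 18, 8
- grey (time / min: intermediate / %, product / %): 2.00: 36, 3; 4.00: 33, 7; 5.00: 24, 8; 8.00: 9, 9
- red (time / min: intermediate / %, product / %): 0.833: 25, 0; 2.50: 38, 7; 5.00: 23, 8; 8.00: 11, 13

(scatter of a reading: 2 percentage points)

- percentages count the starting material that a species holds: one idle adduct counts as two
- product is meant together with its idle adduct
- the stated concentrations are those of everything mixed, before any reaction; amounts are the same in each set-up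
- reactions considered so far: intermediate -> decomposed reagent; starting material + product <-> idle adduct; partner + intermediate -> product; starting material -> intermediate
- the feed brings no volume worth counting
- the earlier runs were made in a closed, stirred flask
- in an amount of product, one idle adduct counts as one product

1. the set-up with the highest amount of intermediate at the outlet or at the end, in percent of the starting material put in ("none" if the first two lie within 2 percentage points) (delta / zeta / alpha / gamma / none)
2. amount of intermediate at the outlet or at the end, in percent of the starting material put in, delta
3. amount of intermediate at the outlet or at the end, in percent of the starting material put in, zeta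
4. amount of intermediate at the outlet or at the end, in percent of the starting material put in, alpha
5. amount of intermediate at the outlet or at the end, in percent of the starting material put in, gamma

1. We take each portion dosed into zeta to run the amber curve on its own clock, so its age at work-up is what counts. Steady dosing spreads those ages evenly from 1.20 min to 6.0 min.

2. First round: the mean age is 3.60 min, and amber, read between its neighbouring points, gives 34.9%.

3. Second round: we put that answer back. Amber rises and then falls across the span, so one age will not do, and we average the readings over the whole span, holding the earliest reading for the youngest sliver. This age-window average, the mean of the batch curve over the ages the portions have at work-up, is 31.5%, which is less than the first round.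

4. Alpha is the amber recipe, read at 6.00 min: 18%. Our figure for zeta stands above that reading by 14 points.

The forecast, made from these same runs, names zeta, with 19% for delta, 31% for zeta (27% to 36%), 18% for alpha and 20% for gamma. Its ground for zeta is that “late-dosed material is younger at work-up”. We take its figures for delta and gamma. For zeta we differ from it by 0.50 points.

The flask gives 19.0% for delta, 31.0% for zeta, 18.3% for alpha and 20.4% for gamma, so zeta leads.

    intermediate → decomposed reagent (k = 0.382 min⁻¹)
    starting material + product ⇌ idle adduct, settled at all times (K = 33.0 M⁻¹)
    partner + intermediate → product (k = 0.628 M⁻¹ min⁻¹)
    starting material → intermediate (k = 0.491 min⁻¹)

Zeta leads gamma by 11 points, and our window average of 31.5% lies 0.50 points above zeta's figure. At half time, the portions in zeta span ages from nothing up to 3.00 min; a like sum over that span, with amber taken as a straight rise from nothing to its earliest reading and divided by the whole dosing time, gives 17.5%, and zeta then holds 19.2% of intermediate.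

All runs were computed with constants of no real substance, and the scatter is random.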